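## Structural features

Labdane numbering is used throughout. The target is a trans-fused decalin (ring A: C1–C5 and C10; ring B: C5–C10) whose C9 carries a two-carbon chain (C11, C12) ending at the α-carbon C13 of an α,β-unsaturated γ-lactone (ring C, C13–C16). C4 bears two hydroxymethyl groups (C18, C19) and is quaternary but not stereogenic; C10 bears the angular methyl and C8 a formyl group (C17). The four stereocentres C5, C10, C9 and C8 are contiguous along ring B: H-5 and H-9 lie on the face opposite the angular methyl (trans fusion, C11 equatorial and cis to the methyl), and the formyl group is equatorial, trans to the C9 chain. Fragile groups are the aldehyde (epimerisable at C8, reactive towards carbanions), the butenolide (opened by alkoxide, reduced by hydride donors and by hydrogen over metals) and the neopentyl 1,3-diol. The real difficulty is the quaternary stereocentre C10, which sits between C5 (itself attached to quaternary C4) and the substituted C9 and has to be made in one absolute configuration. Once C10 is fixed, C5 and C9 can be set by delivering hydrogen to the face away from the methyl group, and C8 by equilibration. Ring B carries carbon substituents on C5, C8, C9 and C10; with an oxygen on C7 it has the substitution pattern of a pentasubstituted salicylate in which C10 is para to that oxygen. Alkylating this para carbon with a three-carbon allyl arm attached to C4 therefore dearomatises ring B, closes ring A and creates C10 in a single operation.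

## Logic of the disconnections

**32 back to 29.** No skeletal bond is cut. 32 is traced to 31 by placing an acetonide on the C4 diol, 31 to 30 by lowering the C17 aldehyde to the alcohol, and 30 to its C17 ether 29. Aldehyde and free diol are the groups least compatible with carbon–carbon bond formation at C12, so they appear last. The forward steps may only be oxidative or mildly acidic, because ring C tolerates neither base nor hydride.

**29 back to 26 and 27.** The C12–C13 bond is cut, between a primary sp3 carbon and the α-carbon of ring C. This removes the whole lactone as purchasable 27 and leaves the primary iodide 26. The forward step is an sp3–sp2 cross-coupling through organozinc 28, which demands that no aldehyde, ester-reactive nucleophile or free hydroxyl is present; hence the ether at C17.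

**26 back to 22.** Only functional groups change, through 25, 24 and 23: the iodide comes from the silyl-protected C12 alcohol and the C17 ether from the ester. The two primary oxygenated carbons C12 and C17 stay distinguishable throughout because one travels as a silyl ether and the other as an ester. The demand is that C8 is already correctly configured in 22, since no later step can correct it.

**22 back to 19.** The C8–H and C7–H bonds are removed: 22 comes from enoate 21, 21 from enol triflate 20, and 20 from β-keto ester 19. The C7 carbonyl is the remnant of the phenol oxygen that drives the key step; removing it by way of the C7=C8 enoate lets C8 be set under thermodynamic control. The forward conjugate reduction must equilibrate the ester into the equatorial position.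

**19 back to 18.** Six C–H bonds are removed by reintroducing the C2=C3, C5=C6 and C8=C9 double bonds. This erases C5 and C9 as stereocentres and leaves C10 as the only one. The demand is that hydrogen reaches C5 and C9 from the face opposite the C10 methyl.

**18 back to 17.** The C1–C10 bond is cut, which opens ring A and rearomatises ring B. The gain is large: 17 is a flat benzene derivative without any stereocentre. The forward step must be a para-selective C-alkylation of a phenolate with control of the enantiotopic faces, and it needs a Z-configured allyl arm.

**17 back to 12 and 13.** 17 comes from 16 by carbonate formation, 16 from 15 and 15 from 14 by adjusting the oxidation level of C17. 14 is cut at the C8–C17 bond into phenol 12 and 13. The carboxyl carbon is introduced only after all hydride reductions of the C4 unit, and the phenoxide directs it to the ortho position. The forward formylation must choose C8 over C6 and tolerate the Z-allylic alcohol and the acetonide.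

**12 back to 9.** No skeletal bond is cut: 12 comes from 11 (aryl silyl ether), 11 from triol 10 (acetonide) and 10 from triester 9. The three ester groups of 9 are the precursors of C18, C19 and C1 at the alcohol level. The reduction must be 1,2-selective and leave the Z-alkene untouched.

**9 back to 7 and 8.** The C3–C4 bond is cut. Conjugate addition of the carbanion of 7 to 8 makes the quaternary C4 and brings in C1–C3 in one step. The demand is kinetic control of the alkene geometry towards Z.

**7 back to 5 and 6.** The aryl C5–C4 bond is cut. It is made by palladium-catalysed arylation of 6 with the aryl bromide 5, which must tolerate one ortho methyl group.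

**5 back to 1 and 2.** 5 comes from 4 by silylation, and 4 is cut at the C9–C11 bond into 1 and 2 through aryllithium 3. The two C–Br bonds of 1 are equivalent by symmetry: one becomes the C9 chain and the other is kept for the C4–C5 bond. The otherwise awkward placement of a chain meta to the hydroxyl and ortho to the methyl is thus solved by the choice of starting material.

## Other disconnections considered

**Alternative 1:** The cut is at C4–C5 and C9–C10, which opens both carbocycles to the acyclic aldehyde A2. In the forward step the enamine of A2 with a chiral imidazolidinone would be oxidised by Cu(OTf)2 to a radical cation. C4 would add to C5 of the E-trisubstituted alkene, the tertiary C10 radical would add to C9 of the allylsilane, and oxidation with loss of silicon would leave the exocyclic methylene of A1.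
- In its favour: two rings, two skeletal bonds and the stereocentres C5, C9 and C10 would arise in one catalytic enantioselective step. The trans fusion follows from chair–chair folding, so no later hydrogenation at C5 is needed. On bonds and stereocentres per step it is better than the chosen plan.
- Against it: C4 of A1 carries only one carbon substituent, so the second hydroxymethyl group has to be added afterwards by an aldol reaction with formaldehyde at a hindered α-carbon. The cascade is best established for polarity-alternating polyenes with aryl terminators, and addition of an unactivated tertiary radical to an allylsilane is an extension of it. A stoichiometric one-electron oxidant is needed. Hydroboration of the 8(17)-alkene should place C17 axial, so equilibration at the aldehyde stage is still required.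
- Comparison: the overall step count is estimated to be lower than for the chosen plan, and both key steps lie beyond secured precedent. The chosen plan is better in that C18, C19, C11 and C12 are all present from the start and its precursor is assembled by robust arene chemistry.

**Alternative 2:** The cut is at C9–C10, a retro-[3,3] step leading to the δ-lactone A4. In the forward step the trimethylsilyl ketene acetal of A4 would rearrange through a boat transition state, breaking C6–O and forming C9–C10, to give the acid A3.
- In its favour: the reaction class (ring-contracting ester-enolate Claisen rearrangement) is known, so on mechanistic precedent it is better than the chosen plan. Chirality is transferred stereospecifically from the C6 carbinol centre to the quaternary C10, C17 is already in place as a protected hydroxymethyl group, and the C4 acetonide is present.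
- Against it: the new bond has to form at a fully substituted alkene carbon whose methyl group points under the tether in the boat, which should make the shift slow. The boat places C11 on the face opposite the C10 methyl, so A3 is the C9 epimer of what the target needs and requires equilibration α to the carboxyl group. C11 is attached to C9 as an acid, so a one-carbon homologation is needed to reach C12. The C5=C6 alkene still has to be hydrogenated to the trans fusion, the same task as in the chosen plan. A4 itself needs two stereocentres.
- Comparison: it is equal in setting ring B and C10 in one step, but worse in step economy because of the epimerisation and homologation.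

**Alternative 3:** The cut is at C5–C10 and C8–C9, which opens both rings to the triene imide A6. In the forward step Me2AlCl would chelate the acyl oxazolidinone and the tethered E,E-diene would add through an endo transition state to give A5.
- In its favour: both rings and the stereocentres C5, C8, C9 and C10 would form at once with direct trans fusion, C18 and C19 are present as the malonate, and auxiliary-controlled Diels–Alder reactions are well established. On bond count and on precedent for the reaction class it is equal to or better than the chosen plan.
- Against it: the dienophile is β,β-disubstituted, and the chelated s-cis conformer suffers allylic strain from the β-methyl group, so reactivity should be low. The dimethyl acetal on the diene is at risk of ionisation by the Lewis acid. C17 emerges axial in A5 and must be equilibrated after acetal hydrolysis, with the risk that the C6=C7 alkene moves into conjugation. C11 is an acyl carbon on C9 and needs a one-carbon homologation, as in alternative 2. The auxiliary is stoichiometric.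
- Comparison: the ring-forming stage is shorter than in the chosen plan. The endgame is longer, whereas the chosen plan carries C11–C12 from the first step and uses a catalytic source of chirality.

Key step: step 12

Remark on the chemistry: the sense of induction of the chiral ligand in step 12 cannot be predicted with certainty, so the ligand antipode that delivers 18 is to be used; 1, 2 (as a THF solution), 6, 8, 13 and 27 are taken as purchasable.

## Route

Step 1
Reactants: 1 3,5-dibromo-4-methylphenol; 2 ethylene oxide
Product: 4 3-bromo-5-(2-hydroxyethyl)-4-methylphenol, via lithium 3-bromo-5-lithio-4-methylphenolate 3 (not isolated)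
Conditions: n-BuLi (2.1 equiv), THF, −78 °C; 2 (3 equiv), −78 °C to rt; H2O
Reagents that add atoms: none
Why: Deprotonation of the phenol followed by bromine–lithium exchange gives the aryllithium, which opens the oxirane by SN2 attack; the two bromines are equivalent by symmetry, so mono-exchange defines the future C9 and C5 positions without any regiochemical question.

Step 2
Reactants: 4 3-bromo-5-(2-hydroxyethyl)-4-methylphenol
Product: 5 bis(triisopropylsilyl) ether of 4 (aryl OTIPS and alkyl OTIPS)
Conditions: TIPSCl (2.4 equiv), imidazole, DMF, rt
Reagents that add atoms: chlorotriisopropylsilane CC(C)[Si](Cl)(C(C)C)C(C)C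
Why: Silylation of both hydroxyls in one operation; the aryl silyl ether is the temporary phenol protection and the alkyl silyl ether masks C12 until step 19.

Step 3
Reactants: 5 bis(triisopropylsilyl) ether of 4; 6 diethyl malonate
Product: 7 diethyl 2-[2-methyl-5-(triisopropylsilyloxy)-3-(2-triisopropylsilyloxyethyl)phenyl]malonate
Conditions: Pd(OAc)2 (2 mol %), P(tBu)3·HBF4 (4 mol %), K3PO4, toluene, 80 °C
Reagents that add atoms: none
Why: Palladium-catalysed α-arylation of a malonate; the bulky electron-rich phosphine allows coupling next to one ortho methyl group, and the product stays as its enolate, which prevents a second arylation.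

Step 4
Reactants: 7 diethyl arylmalonate; 8 methyl propiolate
Product: 9 diethyl 2-aryl-2-[(Z)-3-methoxy-3-oxoprop-1-enyl]malonate (aryl as in 7)
Conditions: KOtBu (10 mol %), THF–tBuOH (10:1), −20 °C
Reagents that add atoms: none
Why: Michael addition of the tertiary malonate carbanion to the alkynoate creates quaternary C4; kinetic protonation of the allenolate on the side away from the new quaternary carbon (overall anti addition) should give the Z-alkene, and low temperature with substoichiometric base limits equilibration to the E isomer.

Step 5
Reactants: 9 Z-configured triester
Product: 10 (Z)-4-aryl-4-(hydroxymethyl)pent-2-ene-1,5-diol (aryl as in 7)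
Conditions: iBu2AlH (8 equiv), CH2Cl2, −78 °C to 0 °C; aq. potassium sodium tartrate
Reagents that add atoms: none
Why: 1,2-Reduction of all three esters by the aluminium hydride, which does not add to the conjugated alkene and leaves the Z geometry and both silyl ethers intact.

Step 6
Reactants: 10 triol
Product: 11 (Z)-3-(5-aryl-2,2-dimethyl-1,3-dioxan-5-yl)prop-2-en-1-ol (aryl as in 7)
Conditions: Me2C(OMe)2, PPTS (cat.), acetone, rt
Reagents that add atoms: 2,2-dimethoxypropane COC(C)(C)OC
Why: Acid-catalysed ketalisation; the six-membered acetonide of the 1,3-diol is strongly favoured over any larger ring that would include the allylic hydroxyl, which stays free.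

Step 7
Reactants: 11 acetonide with aryl and alkyl silyl ethers
Product: 12 3-[5-((Z)-3-hydroxyprop-1-enyl)-2,2-dimethyl-1,3-dioxan-5-yl]-4-methyl-5-(2-triisopropylsilyloxyethyl)phenol
Conditions: TBAF (1.0 equiv), THF, −20 °C
Reagents that add atoms: none
Why: Fluoride cleaves the aryl silyl ether much faster than the primary alkyl silyl ether because phenoxide is the better leaving group, so the phenol is released selectively.

Step 8
Reactants: 12 phenol; 13 paraformaldehyde
Product: 14 2-hydroxy-4-[5-((Z)-3-hydroxyprop-1-enyl)-2,2-dimethyl-1,3-dioxan-5-yl]-5-methyl-6-(2-triisopropylsilyloxyethyl)benzaldehyde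
Conditions: MgCl2, Et3N, 13 (excess), THF, reflux
Reagents that add atoms: none
Why: Magnesium-phenoxide-directed ortho-formylation (Casnati–Skattebøl reaction), in which a second equivalent of formaldehyde oxidises the intermediate benzylic alkoxide; C8 is the only accessible ortho position because C6 is flanked by the quaternary dioxane carbon.

Step 9
Reactants: 14 salicylaldehyde
Product: 15 the corresponding 2-hydroxybenzoic acid
Conditions: NaClO2, NaH2PO4, 2-methyl-2-butene, tBuOH–H2O, rt
Reagents that add atoms: sodium chlorite [Na+].[O-]Cl=O
Why: Pinnick oxidation; chlorite oxidises only the aldehyde, and the alkene scavenger removes hypochlorous acid before it can attack the Z-alkene or the electron-rich ring.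

Step 10
Reactants: 15 salicylic acid
Product: 16 methyl 2-hydroxy-4-[5-((Z)-3-hydroxyprop-1-enyl)-2,2-dimethyl-1,3-dioxan-5-yl]-5-methyl-6-(2-triisopropylsilyloxyethyl)benzoate
Conditions: TMSCHN2 (1.1 equiv), toluene–MeOH, 0 °C
Reagents that add atoms: (trimethylsilyl)diazomethane C[Si](C)(C)C=[N+]=[N-]
Why: Esterification of the carboxylic acid by the diazoalkane; the hydrogen-bonded phenol and the aliphatic alcohol are not acidic enough to be methylated under these conditions.

Step 11
Reactants: 16 methyl salicylate with free allylic alcohol
Product: 17 methyl 2-hydroxy-4-[5-((Z)-3-(methoxycarbonyloxy)prop-1-enyl)-2,2-dimethyl-1,3-dioxan-5-yl]-5-methyl-6-(2-triisopropylsilyloxyethyl)benzoate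
Conditions: ClCO2Me (1.2 equiv), pyridine, CH2Cl2, 0 °C
Reagents that add atoms: methyl chloroformate COC(=O)Cl
Why: Acylation of the primary allylic alcohol; the salicylate hydroxyl is hindered and hydrogen-bonded to the ester and should not react, and any aryl carbonate formed would be cleaved by the methoxide released in step 12.

Step 12
Reactants: 17 Z-allylic carbonate
Product: 18 bicyclic cross-conjugated dienone (C2=C3, C5=C6 and C8=C9 double bonds, C7 ketone, CO2Me on C8, CH2CH2OTIPS on C9, spiro acetonide at C4, quaternary C10 configured as in the target)
Conditions: Pd2(dba)3·CHCl3 (2.5 mol %), trans-N,N'-bis[2-(diphenylphosphino)benzoyl]cyclohexane-1,2-diamine (7.5 mol %, the enantiomer that delivers 18), CH2Cl2 (0.01 M), rt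
Reagents that add atoms: none
Why: Proposed new method: zerovalent palladium ionises the Z-allylic carbonate with inversion to the anti-configured η3-allyl complex, loss of CO2 leaves methoxide, which deprotonates the salicylate hydroxyl, and the phenolate attacks allyl terminus C1 through its para carbon C10 on the allyl face opposite the metal, forming C1–C10 and releasing the catalyst. The closest known reaction types are palladium- or iridium-catalysed intramolecular allylic dearomatisations of para-tethered phenols to spirocyclohexadienones and base-mediated para-alkylations of para-blocked phenols to fused dienones; the new element is an enantioselective para-alkylation that closes a fused six-membered ring from a meta tether. Ring A closes in a 6-endo sense with respect to the allyl unit, which is possible only from the anti allyl isomer that the Z-carbonate delivers, because the Z-alkene ends up inside the ring and attack on C3 would need a four-membered ring. The new stereocentre C10 is controlled by the chiral diphosphine alone: C4 is not stereogenic, so the two arene faces over which the allyl arm can swing are enantiotopic and the ligand pocket must prefer one of them. The step needs site selectivity for C10 over the free ortho carbon C6, C- over O-alkylation, and ring closure faster than anti-to-syn isomerisation. The oxygen cannot reach the allyl unit from its meta position; attack through C6 requires a rotamer about C4–C5 in which a C4 substituent eclipses the C10 methyl, whereas attack through C10 starts from the preferred rotamer in which that methyl is straddled by the allyl arm and one dioxane methylene; and syn–anti exchange would need palladium σ-bonded to the neopentyl-type C3. The methyl on C10 rules out rearomatisation, so the cross-conjugated dienone is the end point, and high dilution suppresses intermolecular O-allylation.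

Step 13
Reactants: 18 dienone
Product: 19 trans-fused β-keto ester (saturated rings A and B, H-5 and H-9 anti to the C10 methyl, C8 as epimers and enol)
Conditions: H2 (4 atm), 10% Pd/C, EtOAc, rt
Reagents that add atoms: none
Why: Heterogeneous hydrogenation of the C2=C3, C5=C6 and doubly activated C8=C9 alkenes; the C10 methyl and the axial C4 methylene are syn-diaxial and shield one face, so hydrogen should add to C5 and C9 from the opposite face, giving the trans fusion and C11 cis to the methyl. C8 stays epimerisable and is fixed in step 16.

Step 14
Reactants: 19 β-keto ester
Product: 20 enol triflate (C7=C8 alkene, OTf on C7, CO2Me on C8)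
Conditions: NaH, THF, 0 °C; PhNTf2, rt
Reagents that add atoms: N-phenylbis(trifluoromethanesulfonimide) O=S(=O)(N(c1ccccc1)S(=O)(=O)C(F)(F)F)C(F)(F)F
Why: O-Sulfonylation of the stabilised β-keto ester enolate, which can only form towards C8 and therefore fixes the double bond between C7 and C8; C9 is not involved.

Step 15
Reactants: 20 enol triflate
Product: 21 α,β-unsaturated ester (C7=C8 alkene, H on C7)
Conditions: Pd(OAc)2 (5 mol %), PPh3 (10 mol %), HCO2H, Et3N, DMF, 60 °C
Reagents that add atoms: none
Why: Palladium-catalysed formate reduction of a vinyl triflate: oxidative addition, decarboxylation of formate to a palladium hydride and reductive elimination replace the C7 oxygen by hydrogen.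

Step 16
Reactants: 21 α,β-unsaturated ester
Product: 22 saturated methyl ester with equatorial CO2Me on C8 (trans to the C9 chain)
Conditions: Mg turnings, MeOH, rt
Reagents that add atoms: none
Why: Dissolving-metal conjugate reduction of the enoate; the ester enolate is protonated and then equilibrated by Mg(OMe)2, which places the ester equatorial because the axial position would be 1,3-diaxial to the C10 methyl.

Step 17
Reactants: 22 equatorial methyl ester
Product: 23 C17 primary alcohol
Conditions: LiAlH4, THF, 0 °C
Reagents that add atoms: none
Why: Hydride reduction of the ester to the primary alcohol; no stereocentre is touched.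

Step 18
Reactants: 23 C17 alcohol
Product: 24 C17 4-methoxybenzyl ether
Conditions: NaH, PMBCl, Bu4NI (cat.), DMF, 0 °C to rt
Reagents that add atoms: 4-methoxybenzyl chloride COc1ccc(CCl)cc1
Why: Williamson etherification; the PMB group is stable to fluoride, iodination and organozinc chemistry and can be removed oxidatively in the presence of ring C.

Step 19
Reactants: 24 PMB ether with C12 silyl ether
Product: 25 C12 primary alcohol
Conditions: TBAF, THF, rt
Reagents that add atoms: none
Why: Fluoride-mediated cleavage of the primary silyl ether; the PMB ether and the acetonide are inert.

Step 20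
Reactants: 25 C12 alcohol
Product: 26 C12 primary iodide
Conditions: I2, PPh3, imidazole, CH2Cl2, 0 °C to rt
Reagents that add atoms: iodine II
Why: Appel-type iodination of an unhindered primary alcohol by SN2 displacement of the oxyphosphonium group.

Step 21
Reactants: 26 C12 iodide; 27 3-bromofuran-2(5H)-one
Product: 29 butenolide PMB ether, via C12 alkylzinc iodide 28 (not isolated)
Conditions: Zn dust (activated), LiCl, THF, 40 °C; then 27, Pd(OAc)2 (3 mol %), SPhos (6 mol %), THF, rt
Reagents that add atoms: none
Why: Negishi coupling: zinc inserts into the primary C–I bond, and the alkylzinc transmetalates to the vinylpalladium species formed from the α-bromobutenolide; the biaryl phosphine promotes reductive elimination over β-hydride loss, and the organozinc is not basic enough to damage the lactone.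

Step 22
Reactants: 29 butenolide PMB ether
Product: 30 butenolide C17 alcohol
Conditions: DDQ, CH2Cl2–pH 7 buffer, 0 °C to rt
Reagents that add atoms: none
Why: Oxidative cleavage of the PMB ether through its benzylic cation; the conditions are neutral and leave the butenolide and the acetonide intact.

Step 23
Reactants: 30 C17 alcohol
Product: 31 C17 aldehyde with C4 acetonide
Conditions: Dess–Martin periodinane, NaHCO3, CH2Cl2, rt
Reagents that add atoms: none
Why: Dess–Martin oxidation of the primary alcohol under buffered, non-basic conditions; the equatorial aldehyde is already the thermodynamically favoured epimer at C8.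

Step 24
Reactants: 31 aldehyde acetonide
Product: 32 CNP0332660.1 (target)
Conditions: AcOH–H2O (4:1), 40 °C
Reagents that add atoms: none
Why: Acid-catalysed hydrolysis of the 1,3-dioxane acetonide; mild aqueous acid affects neither the butenolide nor the configuration at C8.

## Compound list

1 | 3,5-dibromo-4-methylphenol | Cc1c(Br)cc(O)cc1Br | starting material
2 | ethylene oxide | C1CO1 | starting material
3 | lithium 3-bromo-5-lithio-4-methylphenolate | [Li]c1cc(O[Li])cc(Br)c1C | intermediate
4 | 3-bromo-5-(2-hydroxyethyl)-4-methylphenol | Cc1c(Br)cc(O)cc1CCO | intermediate
5 | bis(triisopropylsilyl) ether of 4 | Cc1c(Br)cc(O[Si](C(C)C)(C(C)C)C(C)C)cc1CCO[Si](C(C)C)(C(C)C)C(C)C | intermediate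
6 | diethyl malonate | CCOC(=O)CC(=O)OCC | starting material
7 | diethyl 2-[2-methyl-5-(triisopropylsilyloxy)-3-(2-triisopropylsilyloxyethyl)phenyl]malonate | CCOC(=O)C(C(=O)OCC)c1cc(O[Si](C(C)C)(C(C)C)C(C)C)cc(CCO[Si](C(C)C)(C(C)C)C(C)C)c1C | intermediate
8 | methyl propiolate | COC(=O)C#C | starting material
9 | diethyl 2-aryl-2-[(Z)-3-methoxy-3-oxoprop-1-enyl]malonate | CCOC(=O)C(/C=C\C(=O)OC)(C(=O)OCC)c1cc(O[Si](C(C)C)(C(C)C)C(C)C)cc(CCO[Si](C(C)C)(C(C)C)C(C)C)c1C | intermediate
10 | (Z)-4-aryl-4-(hydroxymethyl)pent-2-ene-1,5-diol | Cc1c(CCO[Si](C(C)C)(C(C)C)C(C)C)cc(O[Si](C(C)C)(C(C)C)C(C)C)cc1C(CO)(CO)/C=C\CO | intermediate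
11 | (Z)-3-(5-aryl-2,2-dimethyl-1,3-dioxan-5-yl)prop-2-en-1-ol, bis-silyl ether | Cc1c(CCO[Si](C(C)C)(C(C)C)C(C)C)cc(O[Si](C(C)C)(C(C)C)C(C)C)cc1C1(/C=C\CO)COC(C)(C)OC1 | intermediate
12 | 3-[5-((Z)-3-hydroxyprop-1-enyl)-2,2-dimethyl-1,3-dioxan-5-yl]-4-methyl-5-(2-triisopropylsilyloxyethyl)phenol | Cc1c(CCO[Si](C(C)C)(C(C)C)C(C)C)cc(O)cc1C1(/C=C\CO)COC(C)(C)OC1 | intermediate
13 | paraformaldehyde (as formaldehyde) | C=O | starting material
14 | 2-hydroxy-4-[5-((Z)-3-hydroxyprop-1-enyl)-2,2-dimethyl-1,3-dioxan-5-yl]-5-methyl-6-(2-triisopropylsilyloxyethyl)benzaldehyde | Cc1c(CCO[Si](C(C)C)(C(C)C)C(C)C)c(C=O)c(O)cc1C1(/C=C\CO)COC(C)(C)OC1 | intermediate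
15 | corresponding 2-hydroxybenzoic acid | Cc1c(CCO[Si](C(C)C)(C(C)C)C(C)C)c(C(=O)O)c(O)cc1C1(/C=C\CO)COC(C)(C)OC1 | intermediate
16 | methyl salicylate with free Z-allylic alcohol | Cc1c(CCO[Si](C(C)C)(C(C)C)C(C)C)c(C(=O)OC)c(O)cc1C1(/C=C\CO)COC(C)(C)OC1 | intermediate
17 | methyl salicylate with Z-allylic methyl carbonate (precursor of the key step) | Cc1c(CCO[Si](C(C)C)(C(C)C)C(C)C)c(C(=O)OC)c(O)cc1C1(/C=C\COC(=O)OC)COC(C)(C)OC1 | intermediate
18 | bicyclic cross-conjugated dienone ester with quaternary C10 | C[C@@]12CC=CC3(COC(C)(C)OC3)C1=CC(=O)C(C(=O)OC)=C2CCO[Si](C(C)C)(C(C)C)C(C)C | intermediate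
19 | trans-fused β-keto ester (C8 unfixed) | C[C@@]12CCCC3(COC(C)(C)OC3)[C@H]1CC(=O)C(C(=O)OC)[C@H]2CCO[Si](C(C)C)(C(C)C)C(C)C | intermediate
20 | enol triflate (C7=C8) | C[C@@]12CCCC3(COC(C)(C)OC3)[C@H]1CC(OS(=O)(=O)C(F)(F)F)=C(C(=O)OC)[C@H]2CCO[Si](C(C)C)(C(C)C)C(C)C | intermediate
21 | α,β-unsaturated ester (C7=C8) | C[C@@]12CCCC3(COC(C)(C)OC3)[C@H]1CC=C(C(=O)OC)[C@H]2CCO[Si](C(C)C)(C(C)C)C(C)C | intermediate
22 | saturated ester, equatorial CO2Me on C8 | C[C@@]12CCCC3(COC(C)(C)OC3)[C@H]1CC[C@H](C(=O)OC)[C@H]2CCO[Si](C(C)C)(C(C)C)C(C)C | intermediate
23 | C17 alcohol | C[C@@]12CCCC3(COC(C)(C)OC3)[C@H]1CC[C@H](CO)[C@H]2CCO[Si](C(C)C)(C(C)C)C(C)C | intermediate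
24 | C17 PMB ether | C[C@@]12CCCC3(COC(C)(C)OC3)[C@H]1CC[C@H](COCc1ccc(OC)cc1)[C@H]2CCO[Si](C(C)C)(C(C)C)C(C)C | intermediate
25 | C12 alcohol | C[C@@]12CCCC3(COC(C)(C)OC3)[C@H]1CC[C@H](COCc1ccc(OC)cc1)[C@H]2CCO | intermediate
26 | C12 iodide | C[C@@]12CCCC3(COC(C)(C)OC3)[C@H]1CC[C@H](COCc1ccc(OC)cc1)[C@H]2CCI | intermediate
27 | 3-bromofuran-2(5H)-one | O=C1OCC=C1Br | starting material
28 | C12 alkylzinc iodide | C[C@@]12CCCC3(COC(C)(C)OC3)[C@H]1CC[C@H](COCc1ccc(OC)cc1)[C@H]2CC[Zn]I | intermediate
29 | butenolide PMB ether | C[C@@]12CCCC3(COC(C)(C)OC3)[C@H]1CC[C@H](COCc1ccc(OC)cc1)[C@H]2CCC1=CCOC1=O | intermediate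
30 | butenolide C17 alcohol | C[C@@]12CCCC3(COC(C)(C)OC3)[C@H]1CC[C@H](CO)[C@H]2CCC1=CCOC1=O | intermediate
31 | C17 aldehyde with C4 acetonide | C[C@@]12CCCC3(COC(C)(C)OC3)[C@H]1CC[C@H](C=O)[C@H]2CCC1=CCOC1=O | intermediate
32 | CNP0332660.1 | C[C@@]12CCCC(CO)(CO)[C@H]1CC[C@H](C=O)[C@H]2CCC1=CCOC1=O | target

## Step count and least certain steps

Total step count: 24. Longest linear sequence: 24 steps (1 to 32); 2, 6, 8, 13 and 27 enter as purchased reagents.

**Step 12 (key step).** The most likely failure is C-alkylation through the unsubstituted ortho carbon C6 followed by rearomatisation, since both C6 and C10 are ortho to the tether and the rotamer argument only biases the choice. Slow closure would also allow anti-to-syn isomerisation of the allyl complex and intermolecular O-allylation, and the enantioface discrimination may be weak because the stereocentre forms on the nucleophile, remote from the metal. Fallback by known chemistry, from 16 back to 18: the allylic alcohol of 16 is converted with methanesulfonyl chloride, 2,4,6-collidine and LiCl into the Z-allylic chloride F1. Treatment with KOtBu in tBuOH–THF at high dilution effects the base-mediated para-alkylation of the phenolate to the racemic dienone F2. Preparative chromatography on a chiral stationary phase then separates 18 from its unwanted enantiomer F3.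

**Step 4.** The most likely failure is loss of Z geometry, either by unselective protonation of the allenolate or by base-mediated reversible addition to the product, which leads to the more stable E isomer. Fallback from 7 back to 10: the sodium enolate of 7 (NaH, THF) is treated with ethyl (Z)-3-iodoacrylate (CCOC(=O)/C=C\I). Addition–elimination at the vinylic carbon proceeds with retention, so the geometry is brought in with the reagent, and gives the Z-configured triethyl ester F4. Reduction with iBu2AlH as in step 5 gives 10.

**Step 13.** The most likely failure is stalling at the tetrasubstituted C8=C9 alkene, with erosion of face selectivity at C5 if forcing conditions become necessary. Fallback from 18 back to 19: lithium (2.2 equiv) in liquid ammonia–THF at −78 °C reduces only the doubly activated C8=C9 bond. Axial protonation at C9 occurs anti to the methyl group and the β-keto ester is protected as its enolate, giving the enone keto ester F5. Hydrogenation over Pd/C then has to saturate only the C2=C3 and C5=C6 bonds and gives 19.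

**Step 8.** The most likely failure is slow formylation at an ortho carbon that is flanked on both sides, with the free allylic alcohol consuming reagent as a hemiformal. Fallback from 12 back to 16: ortho-iodination with I2 and morpholine gives the 2-iodophenol F6. Palladium-catalysed methoxycarbonylation (Pd(OAc)2, 1,3-bis(diphenylphosphino)propane, CO, MeOH, Et3N) then gives 16 directly, bypassing 14 and 15.

**Step 21.** The most likely failure is incomplete zinc insertion or protodezincation, together with decomposition of the base-sensitive bromobutenolide under the coupling conditions. Fallback from 26 back to 29: the lithium enolate of 3-(phenylsulfanyl)oxolan-2-one (LDA, THF–DMPU) is alkylated with 26 to the α-alkyl-α-phenylsulfanyl lactone F7. Oxidation with mCPBA at −78 °C gives the sulfoxide F8, and thermal syn-elimination in toluene towards the ring hydrogen gives 29.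

## Further compounds

F1 | step 12 | Z-allylic chloride of 16 | Cc1c(CCO[Si](C(C)C)(C(C)C)C(C)C)c(C(=O)OC)c(O)cc1C1(/C=C\CCl)COC(C)(C)OC1
F2 | step 12 | racemic dienone | CC12CC=CC3(COC(C)(C)OC3)C1=CC(=O)C(C(=O)OC)=C2CCO[Si](C(C)C)(C(C)C)C(C)C
F3 | step 12 | enantiomer of 18 | C[C@]12CC=CC3(COC(C)(C)OC3)C1=CC(=O)C(C(=O)OC)=C2CCO[Si](C(C)C)(C(C)C)C(C)C
F4 | step 4 | Z-configured triethyl ester analogue of 9 | CCOC(=O)/C=C\C(C(=O)OCC)(C(=O)OCC)c1cc(O[Si](C(C)C)(C(C)C)C(C)C)cc(CCO[Si](C(C)C)(C(C)C)C(C)C)c1C
F5 | step 13 | enone β-keto ester with C2=C3 and C5=C6 retained and H-9 anti to the methyl | C[C@@]12CC=CC3(COC(C)(C)OC3)C1=CC(=O)C(C(=O)OC)[C@H]2CCO[Si](C(C)C)(C(C)C)C(C)C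
F6 | step 8 | 2-iodophenol derived from 12 | Cc1c(CCO[Si](C(C)C)(C(C)C)C(C)C)c(I)c(O)cc1C1(/C=C\CO)COC(C)(C)OC1
F7 | step 21 | α-alkyl-α-phenylsulfanyl lactone (C13 epimers) | C[C@@]12CCCC3(COC(C)(C)OC3)[C@H]1CC[C@H](COCc1ccc(OC)cc1)[C@H]2CCC1(Sc2ccccc2)CCOC1=O
F8 | step 21 | sulfoxide of F7 | C[C@@]12CCCC3(COC(C)(C)OC3)[C@H]1CC[C@H](COCc1ccc(OC)cc1)[C@H]2CCC1(S(=O)c2ccccc2)CCOC1=O
A1 | alternative 1 | trans-decalin 4-carbaldehyde with 8(17)-methylene and C12 pivalate | C[C@@]12CCC[C@H](C=O)[C@H]1CCC(=C)[C@H]2CCOC(=O)C(C)(C)C
A2 | alternative 1 | acyclic polyene aldehyde with allylsilane terminus | O=CCCCC/C(C)=C/CC/C(C[Si](C)(C)C)=C/CCOC(=O)C(C)(C)C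
A3 | alternative 2 | C5=C6 octalin C11 carboxylic acid with quaternary C10 | C[C@@]12CCCC3(COC(C)(C)OC3)C1=CC[C@H](COCc1ccccc1)[C@@H]2C(=O)O
A4 | alternative 2 | 4-(benzyloxymethyl)-6-(cyclohexenyl) δ-lactone | O=C1C[C@@H](COCc2ccccc2)C[C@@H](O1)C1=C(C)CCCC13COC(C)(C)OC3
A5 | alternative 3 | trans-fused octalin imide with axial C8 acetal | C[C@@]12CCCC(C(=O)OC)(C(=O)OC)[C@H]1C=C[C@@H](C(OC)OC)[C@H]2C(=O)N1C(=O)OC[C@H]1Cc1ccccc1
A6 | alternative 3 | triene imide | COC(OC)/C=C/C=C/C(CCC/C(C)=C/C(=O)N1C(=O)OC[C@H]1Cc1ccccc1)(C(=O)OC)C(=O)OC
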